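## The problem

Bisoflavolin N (18) consists of two genistein units joined by a biaryl bond between the C3' carbons of their rings B, each of which lies ortho to a 4'-hydroxyl. A single chlorine at C8 of one ring A is the only feature that breaks the twofold symmetry. There is no stereocentre, and the biaryl axis, flanked only by two hydroxyls and two hydrogens, should rotate freely, so the task is purely regiochemical. Two 3-aryl-4H-chromen-4-one systems must be built on a 2,2'-dioxygenated biphenyl, and one chlorine must go to C8 of one half only, not to C6 and not to ring B. Six phenols must be carried masked and released without touching the aryl chloride, which speaks against hydrogenolysis of benzyl ethers and for methyl ethers cleaved by a Lewis acid. The pyranone rings are the fragile part, because C2 of an isoflavone is opened by hydroxide or alkoxide, so rings C should be closed late and kept away from hot aqueous base. The enabling feature is that ring A is attached to the rest of each chromone through two adjacent carbons, C8a to O1 and C4a to C4, and an aryne can accept an oxygen nucleophile at one carbon and an acyl group at the other. What remains, O1–C2=C3(aryl)–C4, is a 2-aryl-3-hydroxyacrylate, one formylation away from an arylacetic ester, and the 5-oxygen sits exactly where an alkoxy group beside the aryne would place the aryl anion.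

## Retrosynthesis

**18 from 17.** Six O–CH3 bonds are cut, leading back to hexamethyl ether 17. Methyl is preferred to benzyl, whose hydrogenolysis would endanger the C–Cl bond, and to acetals, which would complicate the organolithium and fluoride chemistry. The methyl ethers also steer both the aryne addition and the chlorination. The forward step asks BBr3 to cleave two hindered biphenyl ethers and four ring A ethers in one operation.

**17 from 16.** The C8–Cl bond is cut, giving the symmetric hexamethyl ether 16. The neighbouring option, chlorine carried on the aryne, fails on two counts. Chlorine would flank the triple bond opposite the methoxy group and compete with it for regiocontrol, and both halves would be chlorinated unless two different arynes were added in sequence. In 16 every phenol is methylated, the state in which 5,7-dioxygenated chromones are expected to be halogenated at C8 and not at C6. The cost is that the two rings A are identical and remote, so mono-chlorination is statistical; unreacted 16 can be recycled.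

**16 from 5 and 13.** O1–C8a and C4–C4a are cut in both halves: four bonds and two rings in one step. The partners are bis(3-hydroxyacrylate) 5 and two equivalents of 3,5-dimethoxybenzyne 14, released from silyl triflate 13; the half-reacted compound 15 lies on the way. Two neighbouring cuts were weighed against this one.
- Cutting only C4–C4a (Friedel–Crafts acylation of phenol 6, then insertion of C2) needs three operations on a doubled substrate. It is kept as the fallback.
- Cutting C3–C1' (cross-coupling of a 3-halochromone) requires the chromone to be made separately first.

The aryne cut removes rings A and C together and leaves a precursor with only the biphenyl and two short side chains. The forward reaction needs O-arylation at the aryne carbon remote from methoxy, a cis relation of aryloxy and ester, and acyl capture of the aryl anion faster than protonation. The cis geometry is to be secured by running the reaction on the chelated cesium enolate in THF.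

**5 from 4.** The two bonds between the alpha-carbons and the formyl carbons are cut, giving bis(arylacetate) 4. A crossed Claisen condensation with methyl formate is the standard way to 2-aryl-3-hydroxyacrylates and needs no protecting-group change.

**4 from 2 and 3.** The biaryl bond is cut. Both halves are the same arene, so the partners are bromide 2 and the pinacol boronate 3 made from it. A reductive homocoupling of 2 alone would save one operation and is held in reserve. The cross-coupling is preferred because each partner has a defined role, the conditions are non-reducing, and Suzuki–Miyaura couplings to 2,2'-dialkoxybiaryls are dependable. The forward reaction must tolerate two methyl esters with acidic benzylic protons, which asks for a mild base and little water.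

**3 from 2, 2 from 1.** The C–B bond of 3 is cut back to bromide 2, the methyl ester of commercial acid 1. The bromine of 1 is already ortho to the methoxy group and meta to the acetic acid chain, the pattern needed for C3'. The route stays symmetric until step 9.

**13 from 6.** The S–O bond of the triflate and the C–Si bond are cut: 13 comes from silyl phenol 12, this from silyl carbamate 11, and this from carbamate 7 of commercial 3,5-dimethoxyphenol 6. Lithiation runs through the N-silylated species 8, 9 and 10. Bromination of 6 followed by silyl migration was set aside because 6 can brominate at C2 or C4. The carbamate directs the metal to the carbon between itself and a methoxy group.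

## Roads not taken

Alternative 1: Here the C3–C4 bond of each half is made by a 1,2-aroyl shift. The bis(trans-chalcone epoxide) A2 would be opened by BF3·OEt2 at its benzylic carbons, and migration of each aroyl group would give the bis(alpha-formyl deoxybenzoin) enol A1. Debenzylation and cyclodehydration would then close both rings C.
- Merits: the rearrangement is an established route to isoflavones, and A1 already carries chlorine on one aroyl arm, so no late halogenation is needed. In that respect this road is better than the chosen one.
- Weak points: the advantage only exists if A2 can be assembled unsymmetrically. That means condensing two different ketones with two identical formyl groups on the biphenyl, which is the same statistical problem moved to an earlier and more expensive stage. The benzyl ethers must be removed beside an aryl chloride, which excludes plain hydrogenolysis. The sequence on the doubled substrate is long: aldol, epoxidation, rearrangement, debenzylation and ring closure.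
- Comparison: the chosen plan brings each ring A with both of its bonds in one step and confines the statistical event to one late, recyclable operation.

Alternative 2: This road builds ring B of the chlorinated half from acyclic material. The pyrrolidine enamine of methyl 4-oxobutanoate A5 would add to vinyl ketone A4, and aldol condensation would give racemic cyclohexenone A3, forming C1'–C6' and C2'–C3'. Aromatisation to the phenol and methylation would follow.
- Merits: the biaryl is unsymmetrical from the start, with a bromide on one ring and an acetate chain on the other, so the two chromones could be built in turn and chlorine placed without statistics. That is a real advantage over the chosen plan.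
- Weak points: ring B is a plain 1,2,4-trisubstituted benzene that can be bought as acid 1. The same differentiation could be reached far more cheaply by cross-coupling two different aryl halves. The route creates a stereocentre only to destroy it, needs a dehydrogenation beside an aryl bromide, and uses a polymerisable vinyl ketone. None of this advances rings A and C.
- Comparison: the chosen plan buys ring B and spends its steps on the chromones.

Alternative 3: Here both rings A are made by polyketide folding. The bis(3,5,7-trioxo-8-aryloctanoate) A7, released from a masked dioxinone form, would be treated with Mg(OMe)2 so that C6 of each chain acylates C1. This closes two acylphloroglucinols and gives the bis(2,4,6-trihydroxydeoxybenzoin) A6. Insertion of C2, chlorination and cleavage of only two methyl ethers would finish the synthesis.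
- Merits: the route avoids aryne chemistry and is better in protecting-group economy, since ring A never needs to be methylated.
- Weak points: phloroglucinol-type rings are commercial, and A6 would be reachable by a single Friedel–Crafts acylation of such a ring with the diacid F1 of diester 4, so building the rings adds many steps for no structural gain. The triketo esters can also fold by aldol or pyrone modes, and here that risk is doubled. The free acylphloroglucinol has two equivalent positions, so chlorination would be neither site-selective within a ring nor selective between the halves.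
- Comparison: the chosen plan offers a commercial ring A, four bonds in one step, and methyl ethers that direct chlorine to C8.

Key step: step 8

Assumption: 5 is drawn as its Z,Z-bis-enol; in solution it will equilibrate with formyl tautomers and E-enols, all of which give the same cesium enolate.

## Route

Step 1
Reactants: 1 2-(3-bromo-4-methoxyphenyl)acetic acid
Product: 2 methyl 2-(3-bromo-4-methoxyphenyl)acetate
Conditions: MeOH, cat. H2SO4, reflux
Reagents that add atoms: methanol, CO
Why: Fischer esterification driven by excess methanol; aryl bromide and anisole are inert to acid.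

Step 2
Reactants: 2 methyl 2-(3-bromo-4-methoxyphenyl)acetate
Product: 3 methyl 2-[4-methoxy-3-(4,4,5,5-tetramethyl-1,3,2-dioxaborolan-2-yl)phenyl]acetate
Conditions: B2pin2 (1.1 equiv), Pd(dppf)Cl2 (3 mol %), KOAc, 1,4-dioxane, 90 °C (about half of the stock of 2)
Reagents that add atoms: bis(pinacolato)diboron, CC1(C)OB(OC1(C)C)B1OC(C)(C)C(C)(C)O1
Why: Miyaura borylation: zerovalent palladium inserts into C–Br, acetate assists transmetalation with the diboron, and reductive elimination gives the aryl boronate; KOAc is too weak a base to enolise the arylacetate, and any biaryl formed prematurely is 4 itself.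

Step 3
Reactants: 2 methyl 2-(3-bromo-4-methoxyphenyl)acetate; 3 methyl 2-[4-methoxy-3-(4,4,5,5-tetramethyl-1,3,2-dioxaborolan-2-yl)phenyl]acetate
Product: 4 dimethyl 2,2'-(6,6'-dimethoxybiphenyl-3,3'-diyl)diacetate
Conditions: Pd(OAc)2 (2 mol %), SPhos (4 mol %), K3PO4, toluene/H2O (10:1), 80 °C
Reagents that add atoms: none
Why: Suzuki–Miyaura cross-coupling of the bromide with its own boronate; the bulky, electron-rich biarylphosphine is suited to joining two ortho-methoxy partners, and K3PO4 with little water should spare the methyl esters and the benzylic CH2 groups.

Step 4
Reactants: 4 dimethyl 2,2'-(6,6'-dimethoxybiphenyl-3,3'-diyl)diacetate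
Product: 5 dimethyl (2Z,2'Z)-2,2'-(6,6'-dimethoxybiphenyl-3,3'-diyl)bis(3-hydroxyacrylate)
Conditions: NaH, HCO2Me (excess), THF, 0 °C to rt; then 1 M HCl
Reagents that add atoms: methyl formate, COC=O
Why: Crossed Claisen condensation of each arylacetate enolate with non-enolisable methyl formate; the product leaves the equilibrium as its sodium enolate and should be obtained on acidification as the hydrogen-bonded Z-enol, as is usual for 2-aryl-3-hydroxyacrylates.

Step 5
Reactants: 6 3,5-dimethoxyphenol
Product: 7 3,5-dimethoxyphenyl isopropylcarbamate
Conditions: i-PrNCO, cat. Et3N, CH2Cl2, rt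
Reagents that add atoms: isopropyl isocyanate, CC(C)N=C=O
Why: Amine-catalysed addition of the phenol to the isocyanate gives the N-monoalkyl carbamate, chosen because it directs ortho-lithiation and is later removed under mild base.

Step 6
Reactants: 7 3,5-dimethoxyphenyl isopropylcarbamate
Product: 11 3,5-dimethoxy-2-(trimethylsilyl)phenyl isopropylcarbamate, via N-silyl carbamate 8 (not isolated), via ortho-lithiated N-silyl carbamate 9 (not isolated), via N-silyl C-silyl carbamate 10 (not isolated)
Conditions: TBSOTf, TMEDA, Et2O, 0 °C to rt; n-BuLi (2.2 equiv), TMEDA, −78 °C; TMSCl, −78 °C to rt; aq. NaHSO4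
Reagents that add atoms: chlorotrimethylsilane, C[Si](C)(C)Cl
Why: Directed ortho-metalation: N-silylation in the flask masks the N–H, n-BuLi/TMEDA lithiates the carbon flanked by the carbamate and a methoxy group (two cooperating directors, the carbamate the stronger), TMSCl traps the aryllithium, and the N–Si bond is hydrolysed on work-up.

Step 7
Reactants: 11 3,5-dimethoxy-2-(trimethylsilyl)phenyl isopropylcarbamate
Product: 13 3,5-dimethoxy-2-(trimethylsilyl)phenyl trifluoromethanesulfonate, via 3,5-dimethoxy-2-(trimethylsilyl)phenol 12 (not isolated)
Conditions: DBU, Et2NH, MeCN, 40 °C; then PhNTf2, rt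
Reagents that add atoms: N-phenylbis(trifluoromethanesulfonimide), O=S(=O)(N(c1ccccc1)S(=O)(=O)C(F)(F)F)C(F)(F)F
Why: Base-induced E1cB loss of isopropyl isocyanate (scavenged by Et2NH as the urea) frees the phenoxide, which is triflated in the same flask, so the acid-sensitive ortho-silyl phenol is never handled.

Step 8
Reactants: 5 dimethyl (2Z,2'Z)-2,2'-(6,6'-dimethoxybiphenyl-3,3'-diyl)bis(3-hydroxyacrylate); 13 3,5-dimethoxy-2-(trimethylsilyl)phenyl trifluoromethanesulfonate (two equivalents consumed, about three used)
Product: 16 3,3'-(6,6'-dimethoxybiphenyl-3,3'-diyl)bis(5,7-dimethoxy-4H-chromen-4-one), via 3,5-dimethoxybenzyne 14 (not isolated), via mono-annulated enol ester 15 (not isolated)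
Conditions: CsF (8 equiv), THF, 65 °C, sealed tube
Reagents that add atoms: none
Why: Proposed new method: cesium fluoride turns both enols of 5 into cesium enolates and releases aryne 14 from 13 by attack on silicon with loss of triflate; each enolate oxygen adds to the aryne carbon remote from the flanking methoxy group (O1–C8a), and the resulting aryl anion, cis to the ester across C2=C3, adds to the ester carbonyl and expels methoxide (C4–C4a), giving first 15 and then 16. The closest known reaction type is the fluoride-triggered annulation of arynes with salicylate esters to xanthones, of which a 3-hydroxyacrylate is the ring-free counterpart, together with aryne insertion into beta-keto esters. Each ring C closes by a 6-exo-trig acyl substitution of an aryl anion at an ester, and no stereocentre is formed. Three selectivities are required. Aryne regiochemistry is set by the methoxy group next to the triple bond, which makes the distal carbon electrophilic and stabilises the anion beside itself, so the methoxy groups end at C5 and C7. O- over C-arylation is expected because the alpha-carbon is fully substituted and conjugated to ring B, and because such formyl-ester enolates are alkylated at oxygen in beta-methoxyacrylate synthesis. The cis relation of aryloxy and ester relies on the chelated, U-shaped cesium ion pair, which THF without crown ether should favour. Excess 13 covers aryne lost to the liberated methanol.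

Step 9
Reactants: 16 3,3'-(6,6'-dimethoxybiphenyl-3,3'-diyl)bis(5,7-dimethoxy-4H-chromen-4-one)
Product: 17 8-chloro-3-[5'-(5,7-dimethoxy-4-oxo-4H-chromen-3-yl)-2',6-dimethoxybiphenyl-3-yl]-5,7-dimethoxy-4H-chromen-4-one
Conditions: NCS (0.9 equiv), cat. TFA, MeCN, 0 °C to rt; recovered 16 recycled
Reagents that add atoms: N-chlorosuccinimide, O=C1CCC(=O)N1Cl
Why: Electrophilic aromatic chlorination: ring A with three oxygen donors is the most nucleophilic arene, and with the 5-oxygen methylated attack is expected at C8 (para to the 5-methoxy group and less hindered than C6), as in the 8-halogenation of 5,7-dimethoxyflavones. The two identical rings react statistically, so a slight deficit of NCS limits double chlorination.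

Step 10
Reactants: 17 8-chloro-3-[5'-(5,7-dimethoxy-4-oxo-4H-chromen-3-yl)-2',6-dimethoxybiphenyl-3-yl]-5,7-dimethoxy-4H-chromen-4-one
Product: 18 bisoflavolin N, 8-chloro-3-[5'-(5,7-dihydroxy-4-oxo-4H-chromen-3-yl)-2',6-dihydroxybiphenyl-3-yl]-5,7-dihydroxy-4H-chromen-4-one
Conditions: BBr3 (excess), CH2Cl2, −78 °C to rt (40 °C if needed); then H2O
Reagents that add atoms: none
Why: Lewis-acid ether cleavage: BBr3 coordinates each methoxy oxygen and bromide removes the methyl group by SN2; the aryl chloride, the chromones and the biaryl are stable, and hydrolysis of the aryl borates frees the six phenols.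

## Compound list

1 | 2-(3-bromo-4-methoxyphenyl)acetic acid | COc1ccc(CC(O)=O)cc1Br | starting material
2 | methyl 2-(3-bromo-4-methoxyphenyl)acetate | COC(=O)Cc1ccc(OC)c(Br)c1 | intermediate
3 | methyl 2-[4-methoxy-3-(4,4,5,5-tetramethyl-1,3,2-dioxaborolan-2-yl)phenyl]acetate | COC(=O)Cc1ccc(OC)c(B2OC(C)(C)C(C)(C)O2)c1 | intermediate
4 | dimethyl 2,2'-(6,6'-dimethoxybiphenyl-3,3'-diyl)diacetate | COC(=O)Cc1ccc(OC)c(-c2cc(CC(=O)OC)ccc2OC)c1 | intermediate
5 | dimethyl (2Z,2'Z)-2,2'-(6,6'-dimethoxybiphenyl-3,3'-diyl)bis(3-hydroxyacrylate) | COC(=O)/C(=C\O)c1ccc(OC)c(-c2cc(/C(=C/O)C(=O)OC)ccc2OC)c1 | intermediate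
6 | 3,5-dimethoxyphenol | COc1cc(O)cc(OC)c1 | starting material
7 | 3,5-dimethoxyphenyl isopropylcarbamate | COc1cc(OC)cc(OC(=O)NC(C)C)c1 | intermediate
8 | 3,5-dimethoxyphenyl N-(tert-butyldimethylsilyl)-N-isopropylcarbamate | COc1cc(OC)cc(OC(=O)N(C(C)C)[Si](C)(C)C(C)(C)C)c1 | intermediate (not isolated)
9 | 2-lithio-3,5-dimethoxyphenyl N-(tert-butyldimethylsilyl)-N-isopropylcarbamate | COc1cc(OC)c([Li])c(OC(=O)N(C(C)C)[Si](C)(C)C(C)(C)C)c1 | intermediate (not isolated)
10 | 3,5-dimethoxy-2-(trimethylsilyl)phenyl N-(tert-butyldimethylsilyl)-N-isopropylcarbamate | COc1cc(OC)c([Si](C)(C)C)c(OC(=O)N(C(C)C)[Si](C)(C)C(C)(C)C)c1 | intermediate (not isolated)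
11 | 3,5-dimethoxy-2-(trimethylsilyl)phenyl isopropylcarbamate | COc1cc(OC)c([Si](C)(C)C)c(OC(=O)NC(C)C)c1 | intermediate
12 | 3,5-dimethoxy-2-(trimethylsilyl)phenol (as its DBU salt) | COc1cc(O)c([Si](C)(C)C)c(OC)c1 | intermediate (not isolated)
13 | 3,5-dimethoxy-2-(trimethylsilyl)phenyl trifluoromethanesulfonate | COc1cc(OC)c([Si](C)(C)C)c(OS(=O)(=O)C(F)(F)F)c1 | intermediate
14 | 3,5-dimethoxybenzyne | COC1=CC(OC)=CC#C1 | intermediate (not isolated)
15 | methyl (Z)-2-[5'-(5,7-dimethoxy-4-oxo-4H-chromen-3-yl)-2',6-dimethoxybiphenyl-3-yl]-3-hydroxyacrylate | COC(=O)/C(=C\O)c1ccc(OC)c(-c2cc(-c3coc4cc(OC)cc(OC)c4c3=O)ccc2OC)c1 | intermediate (not isolated)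
16 | 3,3'-(6,6'-dimethoxybiphenyl-3,3'-diyl)bis(5,7-dimethoxy-4H-chromen-4-one) | O=c1c(-c2ccc(OC)c(-c3cc(-c4coc5cc(OC)cc(OC)c5c4=O)ccc3OC)c2)coc2cc(OC)cc(OC)c12 | intermediate
17 | 8-chloro-3-[5'-(5,7-dimethoxy-4-oxo-4H-chromen-3-yl)-2',6-dimethoxybiphenyl-3-yl]-5,7-dimethoxy-4H-chromen-4-one | O=c1c(-c2ccc(OC)c(-c3cc(-c4coc5c(Cl)c(OC)cc(OC)c5c4=O)ccc3OC)c2)coc2cc(OC)cc(OC)c12 | intermediate
18 | bisoflavolin N | O=c1c(-c2ccc(O)c(-c3cc(-c4coc5c(Cl)c(O)cc(O)c5c4=O)ccc3O)c2)coc2cc(O)cc(O)c12 | target

## Step count and risks

Total: 10 steps. Longest linear sequence: 7 steps (1, 2, 3, 4, 8, 9, 10); the aryne branch (steps 5, 6 and 7) joins at step 8.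

**Step 8 (key step, proposed new method).** Several processes could defeat it:
- arylation at the alpha-carbon instead of oxygen, followed by acyl transfer to the aryne (net insertion into the C–CHO bond);
- O-arylation of an extended enolate geometry, which leaves the aryl anion out of reach of the ester;
- protonation of the aryl anion before acyl capture;
- erosion of aryne regiocontrol.

The fallback uses known chemistry only, sets out from 4 and returns at 16. Saponification of 4 (LiOH, THF/H2O, then acid) gives 2,2'-(6,6'-dimethoxybiphenyl-3,3'-diyl)diacetic acid F1. Heating F1 with two equivalents of 6 in BF3·OEt2 at about 85 °C should acylate each phenol ortho to its hydroxyl (Friedel–Crafts/Fries type) to give the bis(deoxybenzoin) 2,2'-(6,6'-dimethoxybiphenyl-3,3'-diyl)bis[1-(2-hydroxy-4,6-dimethoxyphenyl)ethan-1-one] F2. Treatment of F2 with DMF, BF3·OEt2 and MeSO2Cl inserts C2 and closes both rings C to give 16.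

**Step 9.** The two identical rings A cannot be told apart, so unreacted, mono- and dichlorinated material will form together and must be separated. Chlorination at C6 or on ring B may also intrude. The fallback makes the halves separately with known reactions, sets out from 1 and 6 and returns at 17. Acylation of 6 with 1 in BF3·OEt2 gives 2-(3-bromo-4-methoxyphenyl)-1-(2-hydroxy-4,6-dimethoxyphenyl)ethan-1-one F3. Ring closure with DMF, BF3·OEt2 and MeSO2Cl gives 3-(3-bromo-4-methoxyphenyl)-5,7-dimethoxy-4H-chromen-4-one F4. One portion of F4 is chlorinated with a full equivalent of NCS, here without a statistical limit, to 3-(3-bromo-4-methoxyphenyl)-8-chloro-5,7-dimethoxy-4H-chromen-4-one F5. The other portion undergoes Miyaura borylation (B2pin2, Pd(dppf)Cl2, KOAc, dioxane) to 5,7-dimethoxy-3-[4-methoxy-3-(4,4,5,5-tetramethyl-1,3,2-dioxaborolan-2-yl)phenyl]-4H-chromen-4-one F6. Suzuki–Miyaura coupling of F5 with F6 (Pd(PPh3)4, K3PO4, dioxane with a little H2O, 80 °C) should engage the bromide in preference to the hindered, electron-rich chloride and give 17.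

**Step 3.** Protodeboronation of the electron-rich ortho-methoxy boronate could outrun transmetalation in a coupling that joins two ortho-substituted partners, and the aqueous base could saponify the esters. The fallback changes the bond-forming logic from cross-coupling to reductive homocoupling, sets out from 2 and returns at 4. Two molecules of 2 are joined directly with NiCl2(PPh3)2 (10 mol %), PPh3, Zn dust and Et4NI in THF at 50 °C. Zinc reduces divalent nickel to zerovalent nickel, which inserts into C–Br, and the biaryl leaves by reductive elimination under neutral conditions without boron or base. No new compound arises on this way (F0).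

## Further compounds

F1 | step 8 | 2,2'-(6,6'-dimethoxybiphenyl-3,3'-diyl)diacetic acid | OC(=O)Cc1ccc(OC)c(-c2cc(CC(O)=O)ccc2OC)c1
F2 | step 8 | 2,2'-(6,6'-dimethoxybiphenyl-3,3'-diyl)bis[1-(2-hydroxy-4,6-dimethoxyphenyl)ethan-1-one] | COc1cc(O)c(C(=O)Cc2ccc(OC)c(-c3cc(CC(=O)c4c(O)cc(OC)cc4OC)ccc3OC)c2)c(OC)c1
F3 | step 9 | 2-(3-bromo-4-methoxyphenyl)-1-(2-hydroxy-4,6-dimethoxyphenyl)ethan-1-one | COc1cc(O)c(C(=O)Cc2ccc(OC)c(Br)c2)c(OC)c1
F4 | step 9 | 3-(3-bromo-4-methoxyphenyl)-5,7-dimethoxy-4H-chromen-4-one | COc1ccc(-c2coc3cc(OC)cc(OC)c3c2=O)cc1Br
F5 | step 9 | 3-(3-bromo-4-methoxyphenyl)-8-chloro-5,7-dimethoxy-4H-chromen-4-one | COc1ccc(-c2coc3c(Cl)c(OC)cc(OC)c3c2=O)cc1Br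
F6 | step 9 | 5,7-dimethoxy-3-[4-methoxy-3-(4,4,5,5-tetramethyl-1,3,2-dioxaborolan-2-yl)phenyl]-4H-chromen-4-one | COc1ccc(-c2coc3cc(OC)cc(OC)c3c2=O)cc1B1OC(C)(C)C(C)(C)O1
F0 | step 3 | none | none
A1 | alternative 1 | bis(2-aryl-3-hydroxypropenone), enol form of the bis(alpha-formyl deoxybenzoin) with one chlorinated aroyl arm | O=C(c1c(OCc2ccccc2)cc(OC)cc1OC)/C(=C\O)c1ccc(OC)c(-c2cc(/C(=C/O)C(=O)c3c(OCc4ccccc4)c(Cl)c(OC)cc3OC)ccc2OC)c1
A2 | alternative 1 | bis(trans-chalcone epoxide) precursor of A1 (each epoxide trans, racemic, one diastereomer drawn) | O=C(c1c(OCc2ccccc2)cc(OC)cc1OC)[C@@H]1O[C@H]1c1ccc(OC)c(-c2cc([C@H]3O[C@@H]3C(=O)c3c(OCc4ccccc4)c(Cl)c(OC)cc3OC)ccc2OC)c1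
A3 | alternative 2 | methyl 2-[3-(5-bromo-2-methoxyphenyl)-4-oxocyclohex-2-en-1-yl]acetate (racemic) | COC(=O)CC1CCC(=O)C(c2cc(Br)ccc2OC)=C1
A4 | alternative 2 | 1-(5-bromo-2-methoxyphenyl)but-3-en-2-one | C=CC(=O)Cc1cc(Br)ccc1OC
A5 | alternative 2 | methyl 4-oxobutanoate | COC(=O)CCC=O
A6 | alternative 3 | bis(2,4,6-trihydroxydeoxybenzoin) on the 2,2'-dimethoxybiphenyl core | COc1ccc(CC(=O)c2c(O)cc(O)cc2O)cc1-c1cc(CC(=O)c2c(O)cc(O)cc2O)ccc1OC
A7 | alternative 3 | dimethyl bis(3,5,7-trioxo-8-aryloctanoate) on the 2,2'-dimethoxybiphenyl core | COC(=O)CC(=O)CC(=O)CC(=O)Cc1ccc(OC)c(-c2cc(CC(=O)CC(=O)CC(=O)CC(=O)OC)ccc2OC)c1
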